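Readings and results were generated by integration for an exercise, noise included.

Take G, the ratio of target made to target used, in a flask holding substrate at concentration s and target at T. I write G = s(a + bT²)/(dT), where a is the plain conversion, b the autocatalytic one and d the loss of target.

| flask | substrate | remark | time |
|---|---|---|---|
| alpha | 0.053 M | run made earlier |  |
| theta | 0.22 M | run made earlier |  |
| autumn | 0.080 M |  | 10 min |
| spring | 0.15 M |  | 10 min |
| dusk | 0.30 M |  | 10 min |

| run | time / min | target / % | substrate / % |
|---|---|---|---|
| alpha | 0.833 | 4.5 | 93.1 |
| alpha | 2.50 | 5.5 | 78.1 |
| alpha | 5.00 | 4.7 | 65.0 |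
| alpha | 8.00 | 5.4 | 52.4 |
| theta | 2.00 | 6.8 | 80.1 |
| theta | 4.00 | 11.5 | 53.3 |
| theta | 5.00 | 9.0 | 41.5 |
| theta | 8.00 | 3.3 | 28.4 |

(standard deviation of a reading: 1 percentage point)

- [target] at the end for autumn, spring, dusk, in this order
- the shape of the row from first to last (hardly changes / falls all the way / rises, then falls / rises all the way / falls, then rises)

- what may be going on: substrate + 2 target -> 3 target; substrate -> target; substrate <-> dormant form; target -> over-reaction product
- "hardly changes" means that all values lie within two and a half points (for a concentration: within two and a half percent of the largest)

Reading all substrate loss in alpha as conversion gives a = 0.0802 /min. The target readings in alpha stay level, so made equals used, and that gives d = 1.04 /min. The faster loss in theta up to 5.00 min then gives b = 347 /M²/min.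

G is lowest at T = 0.0152 M, and there it equals s/s*, where the ignition level s* = d/(2√(ab)) = 0.0984 M. So I = charge/s* is the made-to-used ratio at the bottleneck.

| flask | I |
|---|---|
| alpha | 0.539 |
| autumn | 0.813 |
| spring | 1.53 |
| theta | 2.24 |
| dusk | 3.05 |

Now the run in slow motion. In the first instants T is near zero, and by my reckoning target has a half-life of ln(2)/d = 0.666 min, which is shorter than the 10 min of the run. So T soon reaches the low balance as/d, where G is near one.

In the middle, alpha, with I below one, held near that balance, since its target readings stayed level. Theta, with I well above one, passed the bottleneck and ran away, its target reading 11.5% and later 3.3%.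

At the end, my reckoning puts autumn on the low balance at 0.00277 M. Spring is the open case: its substrate falls to s* in about 5.26 min, sooner than the asked time. I bet it stays low, at 0.00520 M. Dusk should burn out and leave a trace.

The forecast gave 0.003 M, 0.0053 M and 6.000 × 10⁻⁴ M, shape rises, then falls, with the grounds “above that the system ignites”.

The flask gives 0.00244 M, 0.00462 M and 7.49 × 10⁻⁴ M, shape rises, then falls.

    substrate + 2 target → 3 target (k = 4.30 /M²/s)
    substrate → target (k = 9.10 × 10⁻⁴ /s)
    substrate ⇌ dormant form (K = 0.380, k = 8.20 × 10⁻⁴ /s)
    target → over-reaction product (k = 0.0150 /s)

The row turns at 0.20 M, which is I = 2.03, about twice the ignition level, so spring lies below the turn and dusk above it. The passing of target into over-reaction product, the d in I, has the largest single effect on dusk: without it, target in dusk stands at 0.294 M at the asked time instead of 7.49 × 10⁻⁴ M. Autumn, the second flask, at I = 0.813, stays close to the low balance, with made over used at 0.927 at 10.0 min. The passing of target into over-reaction product is a part of the reason for its low target too: without it, target in autumn stands at 0.0715 M instead of 0.00244 M.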